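The closed flask and its neighbour, the tank, take the same charge, the flask for 30 h and the tank for 30 h on average, and one of them has to be chosen.

    starting material ⇌ intermediate A (K1 = 0.46, k1 = 0.011 /min)
    intermediate A → intermediate B (k2 = 0.0052 /min)
    intermediate B → intermediate C (k3 = 6.2 × 10⁻⁴ /min)
    intermediate C → intermediate D (k4 = 0.0051 /min)
    intermediate C → intermediate E (k5 = 0.011 /min)
    intermediate E → target (k6 = 0.0030 /min)
    target ⇌ intermediate D (K7 = 0.29, k7 = 0.0079 /min)
    intermediate E → intermediate D (k8 = 0.0088 /min)
    2 starting material → homo dimer (k9 = 0.0010 /M/min)
    starting material + target → side product (k10 = 0.19 /M/min)

- grey: starting material 20 mM; a single well-mixed tank run continuously and read at steady state, 30 h in it on average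
- green: starting material 20 mM; time 30 h; a closed flask charged with all of it at once and left for 30 h

1. the set-up with the highest share of target in all that became target or side product, at the outlet or at the end ("none" if the first two lie within 2 percentage points) (grey / green / none)
2. share of target in all that became target or side product, at the outlet or at the end, grey
3. share of target in all that became target or side product, at the outlet or at the end, green

- percentages count the starting material that a species holds: one homo dimer or side product counts as two
- a doubled species enters its step squared and goes two at a time
- the stated concentrations are those of everything mixed, before any reaction; amounts are the same in each set-up
- run time (green): 30 h

**Turnover count.** In the grey tank starting material stands steady, so target goes to side product in a pseudo-first-order way, and side product equals N times target. Here N = x·s, where s is the fraction of the charge standing as starting material and x is k10 times the charge times the residence time, 6.84, the full-charge turnovers. Each side product counts double, so the grey share is one over the sum of one and twice N.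

**First link.** With intermediate A returning, starting material leaves at a net 0.00196 /min. Over 30 h on average in the grey tank, that gives s = 0.220, N = 1.51 and a grey share of 24.9 %.

**Green flask.** In the green flask, a target standing from the start would see 1.93 turnovers by this estimate. But intermediate B moves on at 6.2 × 10⁻⁴ /min, slower than the net loss of starting material, so target is born late. Weighting the turnovers still ahead by the birth rate over 30 h keeps a fraction 0.189. So N = 0.366 and the green share is 57.7 %.

**Weak link.** The grey s ignores that each side product consumes one starting material. By my estimate, a fraction 0.411 of the charge gets past intermediate B in the grey tank. Step 7 is quick against the stay, so each target carries 0.29 of intermediate D and N side products. That makes side product 0.222 of the charge, s falls to 0.172, N to 1.17, and I commit to 29.9 % for grey, less than green.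

**The forecast.** It names green, with 29 % for grey and 63 % for green, higher than my green figure. Its ground is that “most target forms late, after the starting material has largely gone”.

**The result.** The simulation gives green as best, with 29.3 % for the grey tank and 64.7 % for the green flask. Starting material in the grey tank stands at 0.176 of the charge, so N = 1.21 and the turnover rule gives 29.2 %. At three times the residence time the grey tank gives 27.9 %. Through the same rule that is N = 1.29, and with x tripled it puts starting material at 0.0629 of the charge.

(The numbers of this flask are made up, and the outcome is calculated.)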